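Readings and results are simulated with constants of no real substance; noise was put on by code.

The noon run left 8.7% of target against 27.5% of isomer of the product A at 5.00 min, and the flask asked about is that same flask, followed further.

common to all: starting material 22 mM; catalyst 0.42 mol%
- noon: the very flask that is asked about, followed so far
- flask: time 10 min

- noon (time / min: target / %, isomer of the product A / %): 0.417: 11.4, 18.5; 0.667: 12.9, 21.3; 1.00: 13.2, 22.8; 2.00: 11.4, 26.0; 3.00: 10.4, 27.9; 5.00: 8.7, 27.5

(scatter of a reading: 0.5 percentage points)

- in percentages every species weighs as the starting material in it: one idle adduct or self-condensation product counts as two
- for target the idle adduct is counted in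
- steps that have been proposed: 2 starting material -> self-condensation product; starting material <-> target; starting material + target <-> idle adduct; starting material -> uncatalysed product; starting material + catalyst <-> isomer of the product B + catalyst; starting material + catalyst <-> isomer of the product A + catalyst
- in an amount of target, one idle adduct counts as one target

- ratio of target to isomer of the product A at 0.80 s
- ratio of target to isomer of the product A at 10 min
- which of target and isomer of the product A there is more of at 10 min

I took the even case, a ratio of one, as my zero, and called the lead the natural logarithm of the amount of isomer of the product A over the amount of target at a given time. The noon run's lead was 1.15 at 5.00 min. Between the last two readings it grew by 0.0820 min⁻¹, and this rise per minute is the drift. Carrying the drift on to 10 min, I reckoned a ratio of 0.210.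

The forecast gave 0.64 at 0.80 s and 0.21 at 10 min, “with isomer A clearly in the lead”.

The flask gave 0.615 and 0.226, with 5.92% of target against 26.2% of isomer of the product A, so the one ahead was isomer of the product A.

    2 starting material → self-condensation product (k = 4.40 M⁻¹ s⁻¹)
    starting material ⇌ target (K = 1.70, k = 0.0210 s⁻¹)
    starting material + target ⇌ idle adduct, settled at all times (K = 620 M⁻¹)
    starting material → uncatalysed product (k = 0.00230 s⁻¹)
    starting material + catalyst ⇌ isomer of the product B + catalyst, rate k5*[starting material]*[catalyst] forward; the back reaction follows from the equilibrium constant (K = 0.670, k = 450 M⁻¹ s⁻¹)
    starting material + catalyst ⇌ isomer of the product A + catalyst, rate k6*[starting material]*[catalyst] forward; the back reaction follows from the equilibrium constant (K = 9.80, k = 370 M⁻¹ s⁻¹)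

At 0.0489 min, self-condensation used starting material 2.7 times as fast as the forward step to isomer of the product A, and at 10 min this flask held 56.9% of self-condensation product against 26.2% of that isomer. The flask's lead at 10 min was 1.49, worth 18.1 min of my drift above even.

For the neighbour flask at 13 mM, the noon lead and drift taken over unchanged gave 0.210. The computed ratio there was 0.218, with 6.42% of target against 29.4% of isomer of the product A.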